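**Retrosynthetic overview**
- Target ⇐ global O‑demethylation of 5,7‑dimethoxy‑6‑methyl‑2‑nonacosylchromone.
- Key step (instead of the usual Claisen/Baker–Venkataraman acylation of a C‑methylphloroacetophenone): the whole γ‑pyranone ring is made last, in one Pd‑catalysed three‑component carbonylative annulation of an o‑iodophenol, CO (becomes C4) and hentriacont‑1‑yne (becomes C3, C2 and the chain).
- Iodophenol ⇐ mono‑iodination of C2v‑symmetric 3,5‑dimethoxy‑4‑methylphenol ⇐ Ir C–H borylation/oxidation of 2,6‑dimethoxytoluene. The two ortho sites are equivalent and there is only one free OH, so 6‑methyl versus 8‑methyl is fixed by construction.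
- Alkyne ⇐ Ohira–Bestmann homologation of triacontanal ⇐ 1‑triacontanol.
- Ring order: the benzene ring is bought; the pyranone ring is formed in the key step.

Assumption: the side chain is read as unbranched C29 (n‑nonacosyl); the target has no stereocentre or stereogenic double bond, so "single enantiomer" reduces to making the single 6‑methyl constitutional isomer.

**Step 1**  
Reactants: 1 2,6-dimethoxytoluene  
Product: 3 3,5-dimethoxy-4-methylphenol, via aryl pinacol boronate 2 (not isolated)  
Conditions: [Ir(OMe)(cod)]2 (1.5 mol %), dtbpy (3 mol %), HBpin (1.5 equiv), THF, 80 °C; evaporate; then Oxone, acetone/H2O, 0 °C → rt, 15 min  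
Reagents that add atoms: potassium peroxymonosulfate (active component of Oxone), `[K+].[O-]S(=O)(=O)OO`  
Why: Sterically controlled Ir‑catalysed C–H borylation (HBpin supplies the boron of 2) hits the only ring C–H without an ortho substituent, para to the methyl, and Oxone then converts C–B into C–OH at the same carbon (one‑pot borylation/oxidation), giving the symmetric phenol.

**Step 2**  
Reactants: 3 3,5-dimethoxy-4-methylphenol  
Product: 4 2-iodo-3,5-dimethoxy-4-methylphenol  
Conditions: NIS (1.0 equiv), MeCN, −20 → 0 °C, dark  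
Reagents that add atoms: N-iodosuccinimide, `O=C1CCC(=O)N1I`  
Why: Electrophilic aromatic iodination; the two open ring positions are symmetry‑equivalent and strongly activated (ortho to OH and OMe, para to OMe), so one equivalent of NIS can give only this regioisomer, and the crowded product is slower to iodinate again.

**Step 3**  
Reactants: 5 1-triacontanol  
Product: 6 triacontanal  
Conditions: TEMPO (10 mol %), PhI(OAc)2 (1.1 equiv), CHCl3, 40 °C  
Reagents that add atoms: none  
Why: Oxoammonium (TEMPO/PhI(OAc)2) oxidation stops at the aldehyde under anhydrous conditions and tolerates the warm chloroform needed to dissolve the C30 alcohol.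

**Step 4**  
Reactants: 6 triacontanal  
Product: 8 hentriacont-1-yne, via 1-diazohentriacont-1-ene 7 (not isolated)  
Conditions: dimethyl (1-diazo-2-oxopropyl)phosphonate (1.5 equiv), K2CO3 (2.5 equiv), THF/MeOH 2:1, 40 °C  
Reagents that add atoms: dimethyl (1-diazo-2-oxopropyl)phosphonate (Ohira–Bestmann reagent), `CC(=O)C(=[N+]=[N-])P(=O)(OC)OC`  
Why: Seyferth–Gilbert homologation in the Ohira–Bestmann variant: the dimethyl (diazomethyl)phosphonate anion formed in situ olefinates the aldehyde to diazoalkene 7, which loses N2 and undergoes a 1,2‑H shift to the terminal alkyne, adding exactly one carbon.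

**Step 5**  
Reactants: 4 2-iodo-3,5-dimethoxy-4-methylphenol; 8 hentriacont-1-yne (1.2 equiv)  
Product: 11 5,7-dimethoxy-6-methyl-2-nonacosyl-4H-chromen-4-one, via aryl ynone 9 (not isolated), via enaminone 10 (not isolated)  
Conditions: PdCl2(dppf) (5 mol %), CO (20 bar), Et2NH/toluene 1:1, 110 °C, autoclave  
Reagents that add atoms: carbon monoxide, `[C-]#[O+]`  
Why: Pd‑catalysed carbonylative Sonogashira coupling/annulation (known for o‑iodophenols with terminal alkynes): oxidative addition, CO insertion and alkynylation give ynone 9, Et2NH adds conjugately to give enaminone 10, and the only free phenol OH closes 6‑endo by addition–elimination (no 5‑exo aurone), which places the ring oxygen para to the methyl and so gives the 6‑methyl, not the 8‑methyl, chromone.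

**Step 6**  
Reactants: 11 5,7-dimethoxy-6-methyl-2-nonacosyl-4H-chromen-4-one  
Product: 13 5,7-dihydroxy-6-methyl-2-nonacosyl-4H-chromen-4-one, via bis(dibromoboryl) ether 12 (not isolated)  
Conditions: BBr3 (6 equiv), CH2Cl2, −78 °C → rt, 16 h; then ice‑water  
Reagents that add atoms: none  
Why: Lewis‑acid aryl methyl ether cleavage: BBr3 coordinates each OMe (the 5‑OMe assisted by chelation to C4=O), bromide removes the methyl by SN2 as MeBr, and aqueous work‑up hydrolyses the O–B bonds of 12 to the target; anhydrous conditions at or below rt do not open the pyranone, so no Wessely–Moser scrambling to the 8‑methyl isomer is expected.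

**Compound list**
```
1 | 2,6-dimethoxytoluene (1,3-dimethoxy-2-methylbenzene) | COc1cccc(OC)c1C | starting material
2 | 2-(3,5-dimethoxy-4-methylphenyl)-4,4,5,5-tetramethyl-1,3,2-dioxaborolane (aryl pinacol boronate) | COc1cc(B2OC(C)(C)C(C)(C)O2)cc(OC)c1C | intermediate
3 | 3,5-dimethoxy-4-methylphenol | COc1cc(O)cc(OC)c1C | intermediate
4 | 2-iodo-3,5-dimethoxy-4-methylphenol | COc1cc(O)c(I)c(OC)c1C | intermediate
5 | 1-triacontanol | CCCCCCCCCCCCCCCCCCCCCCCCCCCCCCO | starting material
6 | triacontanal | CCCCCCCCCCCCCCCCCCCCCCCCCCCCCC=O | intermediate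
7 | 1-diazohentriacont-1-ene | CCCCCCCCCCCCCCCCCCCCCCCCCCCCCC=C=[N+]=[N-] | intermediate
8 | hentriacont-1-yne | CCCCCCCCCCCCCCCCCCCCCCCCCCCCCC#C | intermediate
9 | 1-(6-hydroxy-2,4-dimethoxy-3-methylphenyl)dotriacont-2-yn-1-one (aryl ynone) | CCCCCCCCCCCCCCCCCCCCCCCCCCCCCC#CC(=O)c1c(O)cc(OC)c(C)c1OC | intermediate
10 | (E)-3-(diethylamino)-1-(6-hydroxy-2,4-dimethoxy-3-methylphenyl)dotriacont-2-en-1-one (enaminone; drawn E, geometry inconsequential) | CCCCCCCCCCCCCCCCCCCCCCCCCCCCC/C(N(CC)CC)=C\C(=O)c1c(O)cc(OC)c(C)c1OC | intermediate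
11 | 5,7-dimethoxy-6-methyl-2-nonacosyl-4H-chromen-4-one | CCCCCCCCCCCCCCCCCCCCCCCCCCCCCc1cc(=O)c2c(OC)c(C)c(OC)cc2o1 | intermediate
12 | 5,7-bis[(dibromoboranyl)oxy]-6-methyl-2-nonacosyl-4H-chromen-4-one (bis(dibromoboryl) ether) | CCCCCCCCCCCCCCCCCCCCCCCCCCCCCc1cc(=O)c2c(OB(Br)Br)c(C)c(OB(Br)Br)cc2o1 | intermediate
13 | 5,7-dihydroxy-6-methyl-2-nonacosyl-4H-chromen-4-one (CNP0186826.0, achiral) | CCCCCCCCCCCCCCCCCCCCCCCCCCCCCc1cc(=O)c2c(O)c(C)c(O)cc2o1 | target
```

**Totals**
Total step count: 6. Longest linear sequence: 4 steps (1 → 3 → 4 → 11 → 13, or 5 → 6 → 8 → 11 → 13).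

**Three steps most likely to fail, with fallbacks**

Step 5 (carbonylative annulation). The risks are aminocarbonylation by Et2NH, direct Sonogashira coupling leading to a benzofuran, slow oxidative addition at the electron‑rich di‑ortho‑substituted iodide, and poor solubility of the wax alkyne. The fallback is CO‑free, sets out from phenol 3 and alkyne 8, and comes back to the route at 11. Ortho‑formylation of 3 (MgCl2, Et3N, paraformaldehyde, MeCN, reflux) gives 6-hydroxy-2,4-dimethoxy-3-methylbenzaldehyde F1. Addition of the lithium acetylide of 8 (n‑BuLi, THF, −78 → 0 °C, 2.5 equiv) gives racemic 1-(6-hydroxy-2,4-dimethoxy-3-methylphenyl)dotriacont-2-yn-1-ol F2. MnO2 (CH2Cl2, rt) oxidises this to ynone 9, now isolated, and Et2NH in EtOH/toluene at 60 °C closes 9 through 10 to 11.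

Step 2 (mono‑iodination). The risks are di‑iodination, oxidation of the very electron‑rich phenol, and protodeiodination during purification. The fallback replaces electrophilic substitution by directed ortho‑metalation, sets out from 3 and comes back at 4. MOMCl and i‑Pr2NEt (CH2Cl2, 0 °C) give 1,3-dimethoxy-5-(methoxymethoxy)-2-methylbenzene F3. n‑BuLi (THF, 0 °C) lithiates the position between OMOM and OMe, and an I2 quench gives 2-iodo-3,5-dimethoxy-1-(methoxymethoxy)-4-methylbenzene F4, with exactly one iodine set by the aryllithium stoichiometry. HCl in MeOH at rt removes the MOM group to give 4.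

Step 4 (Ohira–Bestmann reaction). The C30 aldehyde barely dissolves in methanolic media, so conversion may be incomplete and acetal or aldol by‑products may form. The fallback is a Corey–Fuchs sequence in aprotic solvents, sets out from 6 and comes back at 8. CBr4 and PPh3 (CH2Cl2, 0 °C → rt) give 1,1-dibromohentriacont-1-ene F5, and n‑BuLi (2.2 equiv, THF, −78 → 0 °C) followed by water gives 8.

**Further compounds**
```
F1 | step 5 | 6-hydroxy-2,4-dimethoxy-3-methylbenzaldehyde | O=Cc1c(O)cc(OC)c(C)c1OC
F2 | step 5 | 1-(6-hydroxy-2,4-dimethoxy-3-methylphenyl)dotriacont-2-yn-1-ol (racemic) | CCCCCCCCCCCCCCCCCCCCCCCCCCCCCC#CC(O)c1c(O)cc(OC)c(C)c1OC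
F3 | step 2 | 1,3-dimethoxy-5-(methoxymethoxy)-2-methylbenzene | COCOc1cc(OC)c(C)c(OC)c1
F4 | step 2 | 2-iodo-3,5-dimethoxy-1-(methoxymethoxy)-4-methylbenzene | COCOc1cc(OC)c(C)c(OC)c1I
F5 | step 4 | 1,1-dibromohentriacont-1-ene | CCCCCCCCCCCCCCCCCCCCCCCCCCCCCC=C(Br)Br
```
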